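**Plan**

- Late cuts: the two ester groups, the C12 and C13 methyls on C11 (ester plus MeLi), and the C4=C5 enone, which is traced back to a C1=C5 alkene with oxygen at C3.
- Key cut: C7 carries the carboxyl-level carbon C11 and is joined through C6 to the ring-fusion carbon C5. The C6–C7 bond and a C1=C5 alkene are therefore what a [3,3] shift of a C7=C11(OSi)–O–C1–C5=C6 array leaves behind. Cutting C6–C7 and rejoining C1–O gives a spiro ε-lactone on a 2-methylenecyclopentane.
- The lactone is cut at C8–O (conjugate borylation), C8=C9 (ring-closing metathesis), the C11–O ester bond, C1–C10 (ketone crotylation), C5–C6 and C4–C15 (enolate alkylation and cuprate addition on an (S)-4-silyloxycyclopentenone).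
- Ring order forward: the cyclopentane is present from the start, the seven-membered lactone closes in step 5, the seven-membered carbocycle closes in step 10 as the lactone opens, and the cyclopentenone is unveiled in step 17.
- Stereochemistry: the carbinol C1 by attack anti to the C5 substituent; C10 by the chair transition state of the (E)-crotylboron reagent; C8 by a chiral copper catalyst; C7 by transfer from C1 in the boat [3,3] shift; the final C1–H by equilibrating protonation. The C3 and C4 centres of the starting ring act only as control elements.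

Key step: step 10

Assumption: all intermediates carry the guaiane numbering of the target (C1–C10 ring carbons, C11 with C12/C13, C14 on C10, C15 on C4); in step 7 the ferrocenyl bisphosphine enantiomer is chosen to deliver boron to the C8 face cis to the C10 methyl, and the sense is checked in a first run.

**Route**

Step 1
Reactants: 1 (S)-4-(tert-butyldimethylsilyloxy)cyclopent-2-en-1-one
Product: 2 tert-butyldimethyl{[(1S,2S)-2-methyl-4-(trimethylsilyloxy)cyclopent-3-en-1-yl]oxy}silane (C4 methyl trans to the C3 silyloxy group)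
Conditions: Me2CuLi, TMSCl, Et3N, THF–Et2O, −78 °C
Reagents that add atoms: lithium dimethylcuprate, [Li+].C[Cu-]C; chlorotrimethylsilane, C[Si](C)(C)Cl
Why: Cuprate conjugate addition anti to the C3 silyloxy group sets C4 (with C15), and immediate O-silylation of the enolate forestalls β-elimination of the silyloxy group and fixes the C1=C5 enol ether for step 2.

Step 2
Reactants: 2 silyl enol ether; 3 chloromethyl phenyl sulfide
Product: 4 (2S,3S,4S)-4-(tert-butyldimethylsilyloxy)-3-methyl-2-[(phenylsulfanyl)methyl]cyclopentan-1-one (all-trans)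
Conditions: ZnBr2 (cat.), CH2Cl2, 0 °C to rt
Reagents that add atoms: chloromethyl phenyl sulfide, ClCSc1ccccc1
Why: Lewis-acid-promoted α-(phenylthio)methylation of a silyl enol ether (Mukaiyama-type alkylation through the thionium ion) places the future C6 on C5 anti to the C4 methyl, which is also the thermodynamic arrangement.

Step 3
Reactants: 4 all-trans cyclopentanone; 5 potassium (E)-but-2-enyltrifluoroborate
Product: 6 (1S,2S,3S,4S)-1-[(2S)-but-3-en-2-yl]-4-(tert-butyldimethylsilyloxy)-3-methyl-2-[(phenylsulfanyl)methyl]cyclopentan-1-ol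
Conditions: BF3·OEt2, CH2Cl2, −78 °C; then H2O
Reagents that add atoms: potassium (E)-but-2-enyltrifluoroborate, C/C=C/C[B-](F)(F)F.[K+]
Why: Ketone crotylboration by the crotyldifluoroborane formed in situ runs through a closed Zimmerman–Traxler chair, so attack on the C1 face anti to the C5 thiomethyl and C3 silyloxy groups sets C1, and the (E)-geometry with the branched C5 arm equatorial sets C10 in the anti sense.

Step 4
Reactants: 6 tertiary alcohol; 7 but-3-enoyl chloride
Product: 8 (1S,2S,3S,4S)-1-[(2S)-but-3-en-2-yl]-4-(tert-butyldimethylsilyloxy)-3-methyl-2-[(phenylsulfanyl)methyl]cyclopentyl but-3-enoate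
Conditions: n-BuLi, THF, −78 °C; then 7, −78 to 0 °C
Reagents that add atoms: but-3-enoyl chloride, C=CCC(Cl)=O
Why: O-Acylation of the lithium alkoxide of a hindered tertiary alcohol with an acid chloride brings in C11, C7 and C8, the low temperature keeping the β,γ-alkene out of conjugation.

Step 5
Reactants: 8 diene ester
Product: 9 (1S,2S,3S,5S,11S)-3-(tert-butyldimethylsilyloxy)-2,11-dimethyl-1-[(phenylsulfanyl)methyl]-6-oxaspiro[4.6]undec-9-en-7-one (C8=C9 lactone)
Conditions: second-generation Grubbs catalyst RuCl2(=CHPh)(H2IMes)(PCy3) (5 mol%), CH2Cl2 (5 mM), 40 °C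
Reagents that add atoms: none
Why: Ring-closing metathesis of the two monosubstituted alkenes closes the seven-membered lactone with a cis C8=C9 bond, loses ethene and touches no stereocentre.

Step 6
Reactants: 9 β,γ-unsaturated lactone
Product: 10 (1S,2S,3S,5S,11S)-3-(tert-butyldimethylsilyloxy)-2,11-dimethyl-1-[(phenylsulfanyl)methyl]-6-oxaspiro[4.6]undec-8-en-7-one (C7=C8 lactone)
Conditions: DBU, CH2Cl2, rt
Reagents that add atoms: none
Why: Base-mediated prototropic isomerisation through the C7 dienolate moves the alkene into conjugation with the lactone carbonyl, and C10 lies outside the dienolate and keeps its configuration.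

Step 7
Reactants: 10 α,β-unsaturated lactone
Product: 12 (1S,2S,3S,5S,9R,11S)-3-(tert-butyldimethylsilyloxy)-9-hydroxy-2,11-dimethyl-1-[(phenylsulfanyl)methyl]-6-oxaspiro[4.6]undecan-7-one, via C8 pinacolboronate 11 (not isolated)
Conditions: CuCl (5 mol%), NaOtBu (5 mol%), 1-[2-(diphenylphosphino)ferrocenyl]ethyldicyclohexylphosphine (Josiphos, using the enantiomer that gives 11), B2pin2, MeOH, THF, rt; then NaBO3·4H2O, THF–H2O, 0 °C to rt
Reagents that add atoms: sodium perborate, [Na+].[O-]OB=O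
Why: Copper-catalysed asymmetric conjugate borylation of the unsaturated lactone puts boron on C8 from the face chosen by the chiral bisphosphine, and perborate oxidation with retention should give the C8 alcohol cis to the C10 methyl.

Step 8
Reactants: 12 β-hydroxy lactone
Product: 13 C8 triethylsilyl ether of 12
Conditions: TESCl, imidazole, DMF, 0 °C to rt
Reagents that add atoms: chlorotriethylsilane, CC[Si](CC)(CC)Cl
Why: Silylation of the secondary alcohol gives an ether that withstands step 10 and is later cleaved by dilute acid without loss of the C3 tert-butyldimethylsilyl ether.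

Step 9
Reactants: 13 silyl ether
Product: 15 (2S,3S,5S,9R,11S)-3-(tert-butyldimethylsilyloxy)-2,11-dimethyl-1-methylidene-9-(triethylsilyloxy)-6-oxaspiro[4.6]undecan-7-one, via sulfoxide 14 (not isolated)
Conditions: mCPBA (1.0 equiv), CH2Cl2, −78 °C; then toluene, NaHCO3, 110 °C
Reagents that add atoms: none
Why: Oxidation at sulfur followed by thermal syn-elimination of the sulfoxide, whose only β-hydrogen sits on C5, unveils the exocyclic C5=C6 alkene next to the spiro carbinol carbon.

Step 10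
Reactants: 15 spiro ε-lactone on the 2-methylenecyclopentane
Product: 18 (2S,3S,5S,6R,8S)-2-(tert-butyldimethylsilyloxy)-3,8-dimethyl-6-(triethylsilyloxy)-1,2,3,4,5,6,7,8-octahydroazulene-5-carboxylic acid (C1=C5 alkene; C7 carboxyl cis to the C8 oxygen), via silyl ketene acetal 16 (not isolated), via silyl ester 17 (not isolated)
Conditions: LiN(i-Pr)2, TBSCl, THF–DMPU, −78 °C; then toluene, 100 °C; then AcOH, THF–H2O, 0 °C
Reagents that add atoms: none
Why: LiN(i-Pr)2 deprotonates C7 in the presence of TBSCl, so the lactone enolate is trapped at once as the cyclic silyl ketene acetal 16 (C7=C11(OSi)–O–C1–C5=C6), which on heating undergoes the Ireland–Claisen [3,3] shift: C6–C7 forms, C1–O breaks and the alkene moves to C1=C5. The closest known reaction type is the ring-contracting ester-enolate Claisen rearrangement of lactone silyl ketene acetals bearing a vinyl group on the carbinol carbon, which gives cycloalkenecarboxylic acids. The seven-membered carbocycle (C1, C5, C6, C7, C8, C9, C10) closes by this sigmatropic bond formation through a boat-like transition state, the only one open to an endocyclic ketene acetal whose ends are tied by the C8–C9–C10 bridge, while the seven-membered lactone opens. The new stereocentre C7 is dictated by C1, because C6 can reach C7 only on the lactone face that carries C5; the C8 silyloxy and C10 methyl groups, both trans to C5, therefore end up cis to the C11 carboxyl. The step needs silylation to outrun β-elimination of the C8 silyloxy group, which the in situ quench at −78 °C should secure, and needs a single [3,3] pathway, which holds because C5=C6 is the only alkene within reach.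

Step 11
Reactants: 18 acid
Product: 19 methyl ester of 18
Conditions: TMSCHN2, toluene–MeOH, 0 °C
Reagents that add atoms: (trimethylsilyl)diazomethane, C[Si](C)(C)C=[N+]=[N-]
Why: Esterification by diazomethane released in situ is non-basic, so C7 and both silyl ethers are left alone.

Step 12
Reactants: 19 methyl ester
Product: 22 (2S,3S,5S,6R,8S)-2-(tert-butyldimethylsilyloxy)-5-(2-hydroxypropan-2-yl)-3,8-dimethyl-1,2,3,4,5,6,7,8-octahydroazulen-6-ol, via methyl ketone 20 (not isolated), via triethylsilyl ether 21 (not isolated)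
Conditions: MeLi, CeCl3, THF, −78 to 0 °C; then 1 M HCl, 0 °C
Reagents that add atoms: methyllithium, [Li]C
Why: Double addition of the methylcerium reagent to the ester builds C11 with C12 and C13 while its low basicity avoids enolisation at C7 and loss of the C8 silyloxy group, and the acidic quench cleaves only the triethylsilyl ether.

Step 13
Reactants: 22 diol; 23 methacryloyl chloride
Product: 24 (2S,3S,5S,6R,8S)-2-(tert-butyldimethylsilyloxy)-5-(2-hydroxypropan-2-yl)-3,8-dimethyl-1,2,3,4,5,6,7,8-octahydroazulen-6-yl 2-methylprop-2-enoate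
Conditions: Et3N, DMAP (cat.), CH2Cl2, 0 °C
Reagents that add atoms: methacryloyl chloride, C=C(C)C(Cl)=O
Why: Acylation distinguishes the secondary C8 hydroxyl from the tertiary C11 hydroxyl on steric grounds.

Step 14
Reactants: 24 hydroxy methacrylate
Product: 25 (2S,3S,5S,6R,8S)-5-(2-acetoxypropan-2-yl)-2-(tert-butyldimethylsilyloxy)-3,8-dimethyl-1,2,3,4,5,6,7,8-octahydroazulen-6-yl 2-methylprop-2-enoate
Conditions: Ac2O, DMAP, Et3N, CH2Cl2, 40 °C
Reagents that add atoms: acetic anhydride, CC(=O)OC(C)=O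
Why: DMAP-catalysed acylation with excess anhydride acetylates the remaining hindered tertiary alcohol.

Step 15
Reactants: 25 silyl ether
Product: 26 (2S,3S,5S,6R,8S)-5-(2-acetoxypropan-2-yl)-2-hydroxy-3,8-dimethyl-1,2,3,4,5,6,7,8-octahydroazulen-6-yl 2-methylprop-2-enoate
Conditions: HF·pyridine, THF–pyridine, 0 °C to rt
Reagents that add atoms: none
Why: Fluoride-driven cleavage of the silyl ether frees the C3 hydroxyl and leaves both esters and the alkene untouched.

Step 16
Reactants: 26 C3 alcohol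
Product: 27 (3S,5S,6R,8S)-5-(2-acetoxypropan-2-yl)-3,8-dimethyl-2-oxo-1,2,3,4,5,6,7,8-octahydroazulen-6-yl 2-methylprop-2-enoate (C1=C5 alkene, C3 ketone)
Conditions: Dess–Martin periodinane, NaHCO3, CH2Cl2, 0 °C
Reagents that add atoms: none
Why: Buffered periodinane oxidation converts the secondary alcohol into the C3 ketone without acid or base strong enough to disturb the esters.

Step 17
Reactants: 27 β,γ-unsaturated ketone
Product: 28 (5S,6R,8S,8aR)-5-(2-acetoxypropan-2-yl)-3,8-dimethyl-2-oxo-1,2,4,5,6,7,8,8a-octahydroazulen-6-yl 2-methylprop-2-enoate (target)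
Conditions: DBU (0.2 equiv), CH2Cl2, rt
Reagents that add atoms: none
Why: Base-mediated isomerisation of the cyclopent-3-enone through its dienolate should give the more substituted conjugated C4=C5 enone, and since C1 remains epimerisable through the same dienolate it should settle with C2 trans to the C10 methyl (H-1 anti to H-10), as in the target.

**Compound list**

1 | (S)-4-(tert-butyldimethylsilyloxy)cyclopent-2-en-1-one | O=C1C[C@H](O[Si](C)(C)C(C)(C)C)C=C1 | starting material
2 | tert-butyldimethyl{[(1S,2S)-2-methyl-4-(trimethylsilyloxy)cyclopent-3-en-1-yl]oxy}silane | C[Si](C)(C)OC1=C[C@H](C)[C@@H](O[Si](C)(C)C(C)(C)C)C1 | intermediate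
3 | chloromethyl phenyl sulfide | ClCSc1ccccc1 | starting material
4 | (2S,3S,4S)-4-(tert-butyldimethylsilyloxy)-3-methyl-2-[(phenylsulfanyl)methyl]cyclopentan-1-one | O=C1[C@@H](CSc2ccccc2)[C@H](C)[C@@H](O[Si](C)(C)C(C)(C)C)C1 | intermediate
5 | potassium (E)-but-2-enyltrifluoroborate | C/C=C/C[B-](F)(F)F.[K+] | starting material
6 | (1S,2S,3S,4S)-1-[(2S)-but-3-en-2-yl]-4-(tert-butyldimethylsilyloxy)-3-methyl-2-[(phenylsulfanyl)methyl]cyclopentan-1-ol | C=C[C@H](C)[C@@]1(O)C[C@H](O[Si](C)(C)C(C)(C)C)[C@@H](C)[C@@H]1CSc1ccccc1 | intermediate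
7 | but-3-enoyl chloride | C=CCC(Cl)=O | starting material
8 | but-3-enoate of 6 at the tertiary C1 oxygen | C=C[C@H](C)[C@@]1(OC(=O)CC=C)C[C@H](O[Si](C)(C)C(C)(C)C)[C@@H](C)[C@@H]1CSc1ccccc1 | intermediate
9 | (1S,2S,3S,5S,11S)-3-(tert-butyldimethylsilyloxy)-2,11-dimethyl-1-[(phenylsulfanyl)methyl]-6-oxaspiro[4.6]undec-9-en-7-one | C[C@H]1C=CCC(=O)O[C@@]12C[C@H](O[Si](C)(C)C(C)(C)C)[C@@H](C)[C@@H]2CSc1ccccc1 | intermediate
10 | (1S,2S,3S,5S,11S)-3-(tert-butyldimethylsilyloxy)-2,11-dimethyl-1-[(phenylsulfanyl)methyl]-6-oxaspiro[4.6]undec-8-en-7-one | C[C@H]1CC=CC(=O)O[C@@]12C[C@H](O[Si](C)(C)C(C)(C)C)[C@@H](C)[C@@H]2CSc1ccccc1 | intermediate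
11 | C8 pinacolboronate corresponding to 12 (boron in place of the C8 hydroxyl, same configuration) | C[C@H]1C[C@@H](B3OC(C)(C)C(C)(C)O3)CC(=O)O[C@@]12C[C@H](O[Si](C)(C)C(C)(C)C)[C@@H](C)[C@@H]2CSc1ccccc1 | intermediate
12 | (1S,2S,3S,5S,9R,11S)-3-(tert-butyldimethylsilyloxy)-9-hydroxy-2,11-dimethyl-1-[(phenylsulfanyl)methyl]-6-oxaspiro[4.6]undecan-7-one | C[C@H]1C[C@@H](O)CC(=O)O[C@@]12C[C@H](O[Si](C)(C)C(C)(C)C)[C@@H](C)[C@@H]2CSc1ccccc1 | intermediate
13 | C8 triethylsilyl ether of 12 | C[C@H]1C[C@@H](O[Si](CC)(CC)CC)CC(=O)O[C@@]12C[C@H](O[Si](C)(C)C(C)(C)C)[C@@H](C)[C@@H]2CSc1ccccc1 | intermediate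
14 | sulfoxide of 13 (mixture at sulfur) | C[C@H]1C[C@@H](O[Si](CC)(CC)CC)CC(=O)O[C@@]12C[C@H](O[Si](C)(C)C(C)(C)C)[C@@H](C)[C@@H]2CS(=O)c1ccccc1 | intermediate
15 | (2S,3S,5S,9R,11S)-3-(tert-butyldimethylsilyloxy)-2,11-dimethyl-1-methylidene-9-(triethylsilyloxy)-6-oxaspiro[4.6]undecan-7-one | C[C@H]1C[C@@H](O[Si](CC)(CC)CC)CC(=O)O[C@@]12C[C@H](O[Si](C)(C)C(C)(C)C)[C@@H](C)C2=C | intermediate
16 | tert-butyldimethylsilyl ketene acetal of 15 (endocyclic C7=C11) | C[C@H]1C[C@@H](O[Si](CC)(CC)CC)C=C(O[Si](C)(C)C(C)(C)C)O[C@@]12C[C@H](O[Si](C)(C)C(C)(C)C)[C@@H](C)C2=C | intermediate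
17 | tert-butyldimethylsilyl ester of 18 | CC[Si](CC)(CC)O[C@@H]1C[C@H](C)C2=C([C@H](C)[C@@H](O[Si](C)(C)C(C)(C)C)C2)C[C@@H]1C(=O)O[Si](C)(C)C(C)(C)C | intermediate
18 | (2S,3S,5S,6R,8S)-2-(tert-butyldimethylsilyloxy)-3,8-dimethyl-6-(triethylsilyloxy)-1,2,3,4,5,6,7,8-octahydroazulene-5-carboxylic acid | CC[Si](CC)(CC)O[C@@H]1C[C@H](C)C2=C([C@H](C)[C@@H](O[Si](C)(C)C(C)(C)C)C2)C[C@@H]1C(=O)O | intermediate
19 | methyl ester of 18 | CC[Si](CC)(CC)O[C@@H]1C[C@H](C)C2=C([C@H](C)[C@@H](O[Si](C)(C)C(C)(C)C)C2)C[C@@H]1C(=O)OC | intermediate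
20 | C7 acetyl compound (methyl ketone at C11, both silyl ethers in place) | CC[Si](CC)(CC)O[C@@H]1C[C@H](C)C2=C([C@H](C)[C@@H](O[Si](C)(C)C(C)(C)C)C2)C[C@@H]1C(C)=O | intermediate
21 | C8 triethylsilyl ether of 22 | CC[Si](CC)(CC)O[C@@H]1C[C@H](C)C2=C([C@H](C)[C@@H](O[Si](C)(C)C(C)(C)C)C2)C[C@@H]1C(C)(C)O | intermediate
22 | (2S,3S,5S,6R,8S)-2-(tert-butyldimethylsilyloxy)-5-(2-hydroxypropan-2-yl)-3,8-dimethyl-1,2,3,4,5,6,7,8-octahydroazulen-6-ol | O[C@@H]1C[C@H](C)C2=C([C@H](C)[C@@H](O[Si](C)(C)C(C)(C)C)C2)C[C@@H]1C(C)(C)O | intermediate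
23 | methacryloyl chloride | C=C(C)C(Cl)=O | starting material
24 | (2S,3S,5S,6R,8S)-2-(tert-butyldimethylsilyloxy)-5-(2-hydroxypropan-2-yl)-3,8-dimethyl-1,2,3,4,5,6,7,8-octahydroazulen-6-yl 2-methylprop-2-enoate | C=C(C)C(=O)O[C@@H]1C[C@H](C)C2=C([C@H](C)[C@@H](O[Si](C)(C)C(C)(C)C)C2)C[C@@H]1C(C)(C)O | intermediate
25 | (2S,3S,5S,6R,8S)-5-(2-acetoxypropan-2-yl)-2-(tert-butyldimethylsilyloxy)-3,8-dimethyl-1,2,3,4,5,6,7,8-octahydroazulen-6-yl 2-methylprop-2-enoate | C=C(C)C(=O)O[C@@H]1C[C@H](C)C2=C([C@H](C)[C@@H](O[Si](C)(C)C(C)(C)C)C2)C[C@@H]1C(C)(C)OC(C)=O | intermediate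
26 | (2S,3S,5S,6R,8S)-5-(2-acetoxypropan-2-yl)-2-hydroxy-3,8-dimethyl-1,2,3,4,5,6,7,8-octahydroazulen-6-yl 2-methylprop-2-enoate | C=C(C)C(=O)O[C@@H]1C[C@H](C)C2=C([C@H](C)[C@@H](O)C2)C[C@@H]1C(C)(C)OC(C)=O | intermediate
27 | (3S,5S,6R,8S)-5-(2-acetoxypropan-2-yl)-3,8-dimethyl-2-oxo-1,2,3,4,5,6,7,8-octahydroazulen-6-yl 2-methylprop-2-enoate | C=C(C)C(=O)O[C@@H]1C[C@H](C)C2=C([C@H](C)C(=O)C2)C[C@@H]1C(C)(C)OC(C)=O | intermediate
28 | (5S,6R,8S,8aR)-5-(2-acetoxypropan-2-yl)-3,8-dimethyl-2-oxo-1,2,4,5,6,7,8,8a-octahydroazulen-6-yl 2-methylprop-2-enoate; guaiane numbering (1R,7S,8R,10S) | C=C(C)C(=O)O[C@@H]1C[C@H](C)[C@H]2CC(=O)C(C)=C2C[C@@H]1C(C)(C)OC(C)=O | target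

**Count and risks**

Total steps: 17. Longest linear sequence: 17 steps (from 1).

Steps most likely to fail:

1. Step 10 (key step). The lithium enolate may expel the C8 silyloxide or fragment before it is silylated, or the boat rearrangement may be slower than decomposition of the ketene acetal. The fallback sets out from 12 and returns at 22, and keeps the [3,3] shift but removes the leaving group. Hydroxy lactone 12 is taken without silylation through mCPBA oxidation to the hydroxy sulfoxide F1 and thermolysis (toluene, 110 °C) to the hydroxy methylene lactone F2. LiN(i-Pr)2 (2.2 equiv, THF, −78 °C) then forms first the alkoxide and then the enolate, a Fráter–Seebach-type dianion whose β-oxygen is an oxide and cannot leave. TMSCl gives the bis(trimethylsilyl) ketene acetal F3, and warming gives the rearranged bis(trimethylsilyl) ester F4. Aqueous acid gives the hydroxy acid F5, TMSCHN2 gives the hydroxy methyl ester F6, and excess MeLi with CeCl3 leads to diol 22.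

2. Step 7. Facial selection at C8 by the catalyst may be eroded by the ring, or part of the material may stay deconjugated and unreactive. The fallback sets out from 12 as obtained (its C8 epimer mixture) and returns at 12, and shifts control of C8 from C–B bond formation to ketone reduction. Dess–Martin periodinane gives the β-keto lactone F7. Reduction with NaBH4 (MeOH–CH2Cl2, −78 °C) is expected to deliver hydride along the pseudoaxial trajectory and so give the pseudoequatorial C8 alcohol cis to the C10 methyl, as in reductions of 3-alkylcyclohexanones.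

3. Step 17. Protonation of the dienolate may leave the C1 epimer with C2 cis to the C10 methyl, or conjugation may go toward C1=C2. The fallback sets out from 22 and ends at 28, and sets C1 by directed hydrogenation instead of protonation.
   - Hydrogenation of 22 with [Ir(cod)(PCy3)(py)]PF6 and H2 (CH2Cl2), directed by the C8 and C11 hydroxyls, which lie on the face of the C10 methyl, should add H-1 and H-5 on that face and give the cis-fused decahydroazulene diol F8.
   - Methacrylation as in step 13 gives the methacrylate F9, acetylation as in step 14 gives the acetate F10, HF·pyridine gives the C3 alcohol F11, and Dess–Martin periodinane gives the saturated ketone F12.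
   - TMSOTf and Et3N under equilibrating conditions give the more substituted trimethylsilyl enol ether F13 (C3=C4), and Saegusa–Ito oxidation with Pd(OAc)2 (MeCN) introduces the C4=C5 bond to give 28 with C1 untouched.

Further compounds
F1 | step 10 | sulfoxide of hydroxy lactone 12 | C[C@H]1C[C@@H](O)CC(=O)O[C@@]12C[C@H](O[Si](C)(C)C(C)(C)C)[C@@H](C)[C@@H]2CS(=O)c1ccccc1
F2 | step 10 | (2S,3S,5S,9R,11S)-3-(tert-butyldimethylsilyloxy)-9-hydroxy-2,11-dimethyl-1-methylidene-6-oxaspiro[4.6]undecan-7-one | C[C@H]1C[C@@H](O)CC(=O)O[C@@]12C[C@H](O[Si](C)(C)C(C)(C)C)[C@@H](C)C2=C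
F3 | step 10 | bis(trimethylsilyl) ketene acetal of F2 (C8 trimethylsilyl ether, C7=C11 trimethylsilyl ketene acetal) | C[C@H]1C[C@@H](O[Si](C)(C)C)C=C(O[Si](C)(C)C)O[C@@]12C[C@H](O[Si](C)(C)C(C)(C)C)[C@@H](C)C2=C
F4 | step 10 | trimethylsilyl ester and C8 trimethylsilyl ether of F5 | C[Si](C)(C)O[C@@H]1C[C@H](C)C2=C([C@H](C)[C@@H](O[Si](C)(C)C(C)(C)C)C2)C[C@@H]1C(=O)O[Si](C)(C)C
F5 | step 10 | (2S,3S,5S,6R,8S)-2-(tert-butyldimethylsilyloxy)-6-hydroxy-3,8-dimethyl-1,2,3,4,5,6,7,8-octahydroazulene-5-carboxylic acid | O[C@@H]1C[C@H](C)C2=C([C@H](C)[C@@H](O[Si](C)(C)C(C)(C)C)C2)C[C@@H]1C(=O)O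
F6 | step 10 | methyl ester of F5 | O[C@@H]1C[C@H](C)C2=C([C@H](C)[C@@H](O[Si](C)(C)C(C)(C)C)C2)C[C@@H]1C(=O)OC
F7 | step 7 | (1S,2S,3S,5S,11S)-3-(tert-butyldimethylsilyloxy)-2,11-dimethyl-1-[(phenylsulfanyl)methyl]-6-oxaspiro[4.6]undecane-7,9-dione | C[C@H]1CC(=O)CC(=O)O[C@@]12C[C@H](O[Si](C)(C)C(C)(C)C)[C@@H](C)[C@@H]2CSc1ccccc1
F8 | step 17 | cis-fused decahydroazulene diol from 22 (H-1 and H-5 on the face of the C10 methyl; C8 hydroxyl, C11 hydroxyl, C3 silyl ether) | O[C@@H]1C[C@H](C)[C@H]2C[C@H](O[Si](C)(C)C(C)(C)C)[C@@H](C)[C@H]2C[C@@H]1C(C)(C)O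
F9 | step 17 | C8 methacrylate of F8 | C=C(C)C(=O)O[C@@H]1C[C@H](C)[C@H]2C[C@H](O[Si](C)(C)C(C)(C)C)[C@@H](C)[C@H]2C[C@@H]1C(C)(C)O
F10 | step 17 | C11 acetate of F9 | C=C(C)C(=O)O[C@@H]1C[C@H](C)[C@H]2C[C@H](O[Si](C)(C)C(C)(C)C)[C@@H](C)[C@H]2C[C@@H]1C(C)(C)OC(C)=O
F11 | step 17 | C3 alcohol from F10 | C=C(C)C(=O)O[C@@H]1C[C@H](C)[C@H]2C[C@H](O)[C@@H](C)[C@H]2C[C@@H]1C(C)(C)OC(C)=O
F12 | step 17 | saturated C3 ketone from F11 (4,5-dihydro derivative of 28, cis-fused) | C=C(C)C(=O)O[C@@H]1C[C@H](C)[C@H]2CC(=O)[C@@H](C)[C@H]2C[C@@H]1C(C)(C)OC(C)=O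
F13 | step 17 | trimethylsilyl enol ether of F12 (C3=C4) | C=C(C)C(=O)O[C@@H]1C[C@H](C)[C@H]2CC(O[Si](C)(C)C)=C(C)[C@H]2C[C@@H]1C(C)(C)OC(C)=O
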